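**Retrosynthetic overview**
1. Target 25 ⇐ desilylation and Mitsunobu angeloylation with inversion at C8 ⇐ 8α-hydroxy germacranolide 22.
2. 22 ⇐ acyclic bromoacrylate 20 in one flask: RCM closes the butenolide (lactone ring, first); CrCl2 then turns its CH2Br into an allylchromium that adds through C7 to the C8 enal, closing the ten-membered ring (second) and unmasking the exo-methylene.
3. 20 ⇐ C2–C3 boron aldol of methyl ketone 4 with Z-enal 12, then Evans–Tishchenko reduction (C1–OH anti to C3, acetate placed on O3).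
4. 12 ⇐ crotonaldehyde 5 + propargyl ether 6 (asymmetric alkynylation sets C6; directed trans-hydroalumination/iodination fixes the 4Z olefin; carbonylation adds C3); 4 ⇐ biacetyl 1 + formyl ylide 2.

Locants C1–C15 in the text are germacrane locants (C6 = lactone carbinol, C8 = angelate carbinol, C12 = lactone carbonyl, C15 = CH2OH carbon).
Assumption: (R,R)-ProPhenol and (+)-Ipc2BCl are taken to give the (S)-carbinols drawn at C6 and C3; if either sense proves opposite, the antipodal ligand or reagent is used.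

**Route**

Step 1
Reactants: 1 butane-2,3-dione; 2 2-(triphenyl-λ5-phosphanylidene)acetaldehyde
Product: 3 (2E)-3-methyl-4-oxopent-2-enal
Conditions: 1 (4 equiv), CH2Cl2, 40 °C
Reagents that add atoms: none
Why: Wittig olefination of the activated 1,2-diketone with the stabilised formyl ylide (excess diketone suppresses over-homologation of the product enal) gives the more stable E-olefin with CHO trans to acetyl.

Step 2
Reactants: 3 (2E)-3-methyl-4-oxopent-2-enal
Product: 4 (3E)-5,5-dimethoxy-3-methylpent-3-en-2-one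
Conditions: HC(OMe)3, MeOH, PPTS (cat.), 0 → 23 °C
Reagents that add atoms: trimethyl orthoformate, COC(OC)OC
Why: Acid-catalysed acetalisation is chemoselective for the aldehyde over the conjugated ketone and masks C8 before the ketone is enolised.

Step 3
Reactants: 5 (2E)-but-2-enal; 6 tert-butyl(diphenyl)(prop-2-yn-1-yloxy)silane
Product: 8 (4S,5E)-1-[(tert-butyldiphenylsilyl)oxy]hept-5-en-2-yn-4-ol, via methylzinc acetylide 7 (not isolated)
Conditions: 6, Me2Zn, (R,R)-ProPhenol (10 mol%), Ph3PO (20 mol%), PhMe, 0 °C; then 5, 4 °C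
Reagents that add atoms: none
Why: Zinc–ProPhenol-catalysed asymmetric alkynylation of the enal by the zinc acetylide adds 1,2 and sets the C6 carbinol (S) under ligand control.

Step 4
Reactants: 8 (4S,5E)-1-[(tert-butyldiphenylsilyl)oxy]hept-5-en-2-yn-4-ol
Product: 10 (2Z,4S,5E)-1-[(tert-butyldiphenylsilyl)oxy]-2-iodohepta-2,5-dien-4-ol, via cyclic vinylalanate 9 (not isolated)
Conditions: NaAlH2(OCH2CH2OMe)2, THF, 0 °C; then I2, −78 → 0 °C
Reagents that add atoms: iodine, [I][I]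
Why: Alkoxide-directed trans-hydroalumination puts aluminium on the distal alkyne carbon, cis to the carbinol carbon in a five-membered alanate, and iodinolysis with retention gives the Z-vinyl iodide that fixes the 4,5-olefin geometry.

Step 5
Reactants: 10 (2Z,4S,5E)-1-[(tert-butyldiphenylsilyl)oxy]-2-iodohepta-2,5-dien-4-ol
Product: 11 tert-butyl{[(2Z,4S,5E)-2-iodo-4-[(triethylsilyl)oxy]hepta-2,5-dien-1-yl]oxy}diphenylsilane
Conditions: TESCl, imidazole, CH2Cl2, 0 °C
Reagents that add atoms: chlorotriethylsilane, CC[Si](Cl)(CC)CC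
Why: Silylation caps the C6 hydroxyl, which would otherwise trap the acylpalladium of the next step as a butenolide or close the cis-hydroxy enal to a furan.

Step 6
Reactants: 11 tert-butyl{[(2Z,4S,5E)-2-iodo-4-[(triethylsilyl)oxy]hepta-2,5-dien-1-yl]oxy}diphenylsilane
Product: 12 (2Z,4S,5E)-2-{[(tert-butyldiphenylsilyl)oxy]methyl}-4-[(triethylsilyl)oxy]hepta-2,5-dienal
Conditions: Pd(PPh3)4 (5 mol%), CO (1 atm), Bu3SnH (slow addition), THF, 50 °C
Reagents that add atoms: carbon monoxide, [C-]#[O+]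
Why: Palladium-catalysed reductive carbonylation (formylation) of the vinyl iodide proceeds by oxidative addition, CO insertion and hydride transfer from tin, giving the enal with retention of the Z geometry.

Step 7
Reactants: 12 (2Z,4S,5E)-2-{[(tert-butyldiphenylsilyl)oxy]methyl}-4-[(triethylsilyl)oxy]hepta-2,5-dienal; 4 (3E)-5,5-dimethoxy-3-methylpent-3-en-2-one
Product: 14 (2E,6S,7Z,9S,10E)-7-{[(tert-butyldiphenylsilyl)oxy]methyl}-6-hydroxy-1,1-dimethoxy-3-methyl-9-[(triethylsilyl)oxy]dodeca-2,7,10-trien-4-one, via boron enolate 13 (not isolated)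
Conditions: 4, (+)-Ipc2BCl, Et3N, Et2O, 0 °C; then 12, −78 → −20 °C; H2O2, pH 7 buffer, MeOH, 0 °C
Reagents that add atoms: none
Why: Paterson boron aldol, in which the kinetic diisopinocampheylboron enolate of the methyl ketone adds 1,2 to the enal through a closed transition state and the Ipc ligands direct attack to the aldehyde si face, setting C3 (S) under reagent control.

Step 8
Reactants: 14 (2E,6S,7Z,9S,10E)-7-{[(tert-butyldiphenylsilyl)oxy]methyl}-6-hydroxy-1,1-dimethoxy-3-methyl-9-[(triethylsilyl)oxy]dodeca-2,7,10-trien-4-one; 15 acetaldehyde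
Product: 16 (2E,4S,6S,7Z,9S,10E)-7-{[(tert-butyldiphenylsilyl)oxy]methyl}-4-hydroxy-1,1-dimethoxy-3-methyl-9-[(triethylsilyl)oxy]dodeca-2,7,10-trien-6-yl acetate
Conditions: 15 (10 equiv), SmI2 (30 mol%), THF, −10 °C
Reagents that add atoms: none
Why: Evans–Tishchenko reduction, in which the samarium-bound hemiacetal of acetaldehyde delivers hydride intramolecularly to the ketone through a chair transition state, gives the 1,3-anti C1 carbinol (S) and leaves the acetate on O3 in the same step.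

Step 9
Reactants: 16 (2E,4S,6S,7Z,9S,10E)-7-{[(tert-butyldiphenylsilyl)oxy]methyl}-4-hydroxy-1,1-dimethoxy-3-methyl-9-[(triethylsilyl)oxy]dodeca-2,7,10-trien-6-yl acetate
Product: 17 (2E,4S,6S,7Z,9S,10E)-4-[(tert-butyldimethylsilyl)oxy]-7-{[(tert-butyldiphenylsilyl)oxy]methyl}-1,1-dimethoxy-3-methyl-9-[(triethylsilyl)oxy]dodeca-2,7,10-trien-6-yl acetate
Conditions: TBSOTf (1.05 equiv), 2,6-lutidine, CH2Cl2, −78 °C
Reagents that add atoms: tert-butyldimethylsilyl trifluoromethanesulfonate, CC(C)(C)[Si](C)(C)OS(=O)(=O)C(F)(F)F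
Why: Fast low-temperature silylation caps the C1 hydroxyl before any 1,3-acetyl migration and differentiates it from the hydroxyls released later.

Step 10
Reactants: 17 (2E,4S,6S,7Z,9S,10E)-4-[(tert-butyldimethylsilyl)oxy]-7-{[(tert-butyldiphenylsilyl)oxy]methyl}-1,1-dimethoxy-3-methyl-9-[(triethylsilyl)oxy]dodeca-2,7,10-trien-6-yl acetate
Product: 18 (2E,4S,6S,7Z,9S,10E)-4-[(tert-butyldimethylsilyl)oxy]-7-{[(tert-butyldiphenylsilyl)oxy]methyl}-9-hydroxy-3-methyl-1-oxododeca-2,7,10-trien-6-yl acetate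
Conditions: AcOH/THF/H2O (3:1:1), 23 °C
Reagents that add atoms: water, O
Why: Mild aqueous acid cleaves the secondary TES ether and hydrolyses the allylic dimethyl acetal to the E-enal, while the TBS ether, TBDPS ether and acetate survive.

Step 11
Reactants: 18 (2E,4S,6S,7Z,9S,10E)-4-[(tert-butyldimethylsilyl)oxy]-7-{[(tert-butyldiphenylsilyl)oxy]methyl}-9-hydroxy-3-methyl-1-oxododeca-2,7,10-trien-6-yl acetate; 19 2-(bromomethyl)prop-2-enoic acid
Product: 20 (2E,4S,6S,7Z,9S,10E)-6-(acetyloxy)-4-[(tert-butyldimethylsilyl)oxy]-7-{[(tert-butyldiphenylsilyl)oxy]methyl}-3-methyl-1-oxododeca-2,7,10-trien-9-yl 2-(bromomethyl)prop-2-enoate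
Conditions: 19, DIC, DMAP (10 mol%), CH2Cl2, 0 °C
Reagents that add atoms: none
Why: Steglich esterification acylates the only free hydroxyl (C6) with retention, attaching the future C11–C13 unit and the lactone carbonyl.

Step 12
Reactants: 20 (2E,4S,6S,7Z,9S,10E)-6-(acetyloxy)-4-[(tert-butyldimethylsilyl)oxy]-7-{[(tert-butyldiphenylsilyl)oxy]methyl}-3-methyl-1-oxododeca-2,7,10-trien-9-yl 2-(bromomethyl)prop-2-enoate
Product: 22 (1S,3S,4Z,6R,7R,8S,9E)-3-acetoxy-1-[(tert-butyldimethylsilyl)oxy]-15-[(tert-butyldiphenylsilyl)oxy]-8-hydroxygermacra-4,9,11(13)-trien-12,6-olide, via bromolactone 21 (not isolated)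
Conditions: RuCl2(H2IMes)(=CH-C6H4-2-OiPr) (second-generation Hoveyda–Grubbs catalyst, 5 mol%), PhMe (5 mM), 80 °C; then slow addition to CrCl2 (10 equiv), THF/DMF (4:1), 23 °C (final 1.5 mM)
Reagents that add atoms: none
Why: Proposed new method: RCM of the 2-(bromomethyl)acrylate with the propenyl group (initiation at the disubstituted olefin, loss of propene) first closes the butenolide, and divalent chromium then inserts into the allylic C–Br bond so that the allylchromium adds through its γ-carbon C7 (SE2′, on the butenolide face anti to the C6 alkenyl group, giving the 6,7-trans lactone) to the tethered enal in a closed chair transition state with the enal residue equatorial (predicted 8S, 8α-OH), which closes the ten-membered ring and moves the olefin to the exo-methylene; the closest known chemistry is RCM of acrylates of allylic alcohols to butenolides, Nozaki–Hiyama/Barbier allylation of aldehydes by 3-(bromomethyl)butenolides and chromium-mediated macrocyclising allylations to germacranolides.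

Step 13
Reactants: 22 (1S,3S,4Z,6R,7R,8S,9E)-3-acetoxy-1-[(tert-butyldimethylsilyl)oxy]-15-[(tert-butyldiphenylsilyl)oxy]-8-hydroxygermacra-4,9,11(13)-trien-12,6-olide; 23 (2Z)-2-methylbut-2-enoic acid
Product: 24 (1S,3S,4Z,6R,7R,8R,9E)-3-acetoxy-8-[(2Z)-2-methylbut-2-enoyloxy]-1-[(tert-butyldimethylsilyl)oxy]-15-[(tert-butyldiphenylsilyl)oxy]germacra-4,9,11(13)-trien-12,6-olide
Conditions: 23, PPh3, DIAD, PhMe, 0 → 23 °C
Reagents that add atoms: none
Why: Mitsunobu esterification, in which angelate displaces the C8 oxyphosphonium by SN2, inverts C8 (S to R) and installs the Z-ester under neutral conditions that do not isomerise it to the tiglate.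

Step 14
Reactants: 24 (1S,3S,4Z,6R,7R,8R,9E)-3-acetoxy-8-[(2Z)-2-methylbut-2-enoyloxy]-1-[(tert-butyldimethylsilyl)oxy]-15-[(tert-butyldiphenylsilyl)oxy]germacra-4,9,11(13)-trien-12,6-olide
Product: 25 (1S,3S,4Z,6R,7R,8R,9E)-3-acetoxy-8-[(2Z)-2-methylbut-2-enoyloxy]-1,15-dihydroxygermacra-4,9,11(13)-trien-12,6-olide
Conditions: HF·pyridine, pyridine, THF, 0 → 23 °C
Reagents that add atoms: none
Why: Buffered fluoride cleaves both silyl ethers without acyl migration, lactone opening or conjugate addition, leaving all five stereocentres untouched.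

**Compound list**
1 | butane-2,3-dione | CC(=O)C(C)=O | starting material
2 | 2-(triphenyl-λ5-phosphanylidene)acetaldehyde | O=CC=P(c1ccccc1)(c1ccccc1)c1ccccc1 | starting material
3 | (2E)-3-methyl-4-oxopent-2-enal | CC(=O)/C(C)=C/C=O | intermediate
4 | (3E)-5,5-dimethoxy-3-methylpent-3-en-2-one | CC(=O)/C(C)=C/C(OC)OC | intermediate
5 | (2E)-but-2-enal | C/C=C/C=O | starting material
6 | tert-butyl(diphenyl)(prop-2-yn-1-yloxy)silane | C#CCO[Si](c1ccccc1)(c1ccccc1)C(C)(C)C | starting material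
7 | methyl{3-[(tert-butyldiphenylsilyl)oxy]prop-1-yn-1-yl}zinc | C[Zn]C#CCO[Si](c1ccccc1)(c1ccccc1)C(C)(C)C | intermediate
8 | (4S,5E)-1-[(tert-butyldiphenylsilyl)oxy]hept-5-en-2-yn-4-ol | C/C=C/[C@H](O)C#CCO[Si](c1ccccc1)(c1ccccc1)C(C)(C)C | intermediate
9 | sodium (5S)-3-{[(tert-butyldiphenylsilyl)oxy]methyl}-2,2-bis(2-methoxyethoxy)-5-[(1E)-prop-1-en-1-yl]-2,5-dihydro-1,2-oxaaluminol-2-uide | [Na+].C/C=C/[C@@H]1O[Al-](OCCOC)(OCCOC)C(CO[Si](c2ccccc2)(c2ccccc2)C(C)(C)C)=C1 | intermediate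
10 | (2Z,4S,5E)-1-[(tert-butyldiphenylsilyl)oxy]-2-iodohepta-2,5-dien-4-ol | C/C=C/[C@H](O)/C=C(/CO[Si](c1ccccc1)(c1ccccc1)C(C)(C)C)I | intermediate
11 | tert-butyl{[(2Z,4S,5E)-2-iodo-4-[(triethylsilyl)oxy]hepta-2,5-dien-1-yl]oxy}diphenylsilane | C/C=C/[C@H](O[Si](CC)(CC)CC)/C=C(/CO[Si](c1ccccc1)(c1ccccc1)C(C)(C)C)I | intermediate
12 | (2Z,4S,5E)-2-{[(tert-butyldiphenylsilyl)oxy]methyl}-4-[(triethylsilyl)oxy]hepta-2,5-dienal | C/C=C/[C@H](O[Si](CC)(CC)CC)/C=C(/CO[Si](c1ccccc1)(c1ccccc1)C(C)(C)C)C=O | intermediate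
13 | (3E)-2-{[bis((1S,2R,3S,5S)-2,6,6-trimethylbicyclo[3.1.1]heptan-3-yl)boranyl]oxy}-5,5-dimethoxy-3-methylpenta-1,3-diene | C=C(OB([C@H]1C[C@H]2C[C@@H]([C@@H]1C)C2(C)C)[C@H]1C[C@H]2C[C@@H]([C@@H]1C)C2(C)C)/C(C)=C/C(OC)OC | intermediate
14 | (2E,6S,7Z,9S,10E)-7-{[(tert-butyldiphenylsilyl)oxy]methyl}-6-hydroxy-1,1-dimethoxy-3-methyl-9-[(triethylsilyl)oxy]dodeca-2,7,10-trien-4-one | C/C=C/[C@H](O[Si](CC)(CC)CC)/C=C(/CO[Si](c1ccccc1)(c1ccccc1)C(C)(C)C)[C@@H](O)CC(=O)/C(C)=C/C(OC)OC | intermediate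
15 | acetaldehyde | CC=O | starting material
16 | (2E,4S,6S,7Z,9S,10E)-7-{[(tert-butyldiphenylsilyl)oxy]methyl}-4-hydroxy-1,1-dimethoxy-3-methyl-9-[(triethylsilyl)oxy]dodeca-2,7,10-trien-6-yl acetate | C/C=C/[C@H](O[Si](CC)(CC)CC)/C=C(/CO[Si](c1ccccc1)(c1ccccc1)C(C)(C)C)[C@@H](OC(C)=O)C[C@H](O)/C(C)=C/C(OC)OC | intermediate
17 | (2E,4S,6S,7Z,9S,10E)-4-[(tert-butyldimethylsilyl)oxy]-7-{[(tert-butyldiphenylsilyl)oxy]methyl}-1,1-dimethoxy-3-methyl-9-[(triethylsilyl)oxy]dodeca-2,7,10-trien-6-yl acetate | C/C=C/[C@H](O[Si](CC)(CC)CC)/C=C(/CO[Si](c1ccccc1)(c1ccccc1)C(C)(C)C)[C@@H](OC(C)=O)C[C@H](O[Si](C)(C)C(C)(C)C)/C(C)=C/C(OC)OC | intermediate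
18 | (2E,4S,6S,7Z,9S,10E)-4-[(tert-butyldimethylsilyl)oxy]-7-{[(tert-butyldiphenylsilyl)oxy]methyl}-9-hydroxy-3-methyl-1-oxododeca-2,7,10-trien-6-yl acetate | C/C=C/[C@H](O)/C=C(/CO[Si](c1ccccc1)(c1ccccc1)C(C)(C)C)[C@@H](OC(C)=O)C[C@H](O[Si](C)(C)C(C)(C)C)/C(C)=C/C=O | intermediate
19 | 2-(bromomethyl)prop-2-enoic acid | C=C(CBr)C(=O)O | starting material
20 | (2E,4S,6S,7Z,9S,10E)-6-(acetyloxy)-4-[(tert-butyldimethylsilyl)oxy]-7-{[(tert-butyldiphenylsilyl)oxy]methyl}-3-methyl-1-oxododeca-2,7,10-trien-9-yl 2-(bromomethyl)prop-2-enoate | C/C=C/[C@H](OC(=O)C(=C)CBr)/C=C(/CO[Si](c1ccccc1)(c1ccccc1)C(C)(C)C)[C@@H](OC(C)=O)C[C@H](O[Si](C)(C)C(C)(C)C)/C(C)=C/C=O | intermediate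
21 | (2E,4S,6S,7Z)-8-[(2R)-4-(bromomethyl)-5-oxo-2,5-dihydrofuran-2-yl]-4-[(tert-butyldimethylsilyl)oxy]-7-{[(tert-butyldiphenylsilyl)oxy]methyl}-3-methyl-1-oxoocta-2,7-dien-6-yl acetate | O=C1O[C@@H](C=C1CBr)/C=C(/CO[Si](c2ccccc2)(c2ccccc2)C(C)(C)C)[C@@H](OC(C)=O)C[C@H](O[Si](C)(C)C(C)(C)C)/C(C)=C/C=O | intermediate
22 | (1S,3S,4Z,6R,7R,8S,9E)-3-acetoxy-1-[(tert-butyldimethylsilyl)oxy]-15-[(tert-butyldiphenylsilyl)oxy]-8-hydroxygermacra-4,9,11(13)-trien-12,6-olide | C=C1C(=O)O[C@@H]2/C=C(/CO[Si](c3ccccc3)(c3ccccc3)C(C)(C)C)[C@@H](OC(C)=O)C[C@H](O[Si](C)(C)C(C)(C)C)/C(C)=C/[C@H](O)[C@@H]12 | intermediate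
23 | (2Z)-2-methylbut-2-enoic acid (angelic acid) | C/C=C(/C)C(=O)O | starting material
24 | (1S,3S,4Z,6R,7R,8R,9E)-3-acetoxy-8-[(2Z)-2-methylbut-2-enoyloxy]-1-[(tert-butyldimethylsilyl)oxy]-15-[(tert-butyldiphenylsilyl)oxy]germacra-4,9,11(13)-trien-12,6-olide | C=C1C(=O)O[C@@H]2/C=C(/CO[Si](c3ccccc3)(c3ccccc3)C(C)(C)C)[C@@H](OC(C)=O)C[C@H](O[Si](C)(C)C(C)(C)C)/C(C)=C/[C@@H](OC(=O)/C(C)=C\C)[C@@H]12 | intermediate
25 | (1S,3S,4Z,6R,7R,8R,9E)-3-acetoxy-8-[(2Z)-2-methylbut-2-enoyloxy]-1,15-dihydroxygermacra-4,9,11(13)-trien-12,6-olide (CNP0153210.6) | C=C1C(=O)O[C@@H]2/C=C(/CO)[C@@H](OC(C)=O)C[C@H](O)/C(C)=C/[C@@H](OC(=O)/C(C)=C\C)[C@@H]12 | target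

**Step count**
Total: 14 steps. Longest linear sequence: 12 steps (steps 3–14, from 5 and 6).

**Three steps most likely to fail, with fallbacks**

Step 12 (ruthenium-to-chromium hand-over, ten-membered ring closure, possible 6,12 to 8,12 translactonisation of the 8α-alkoxide). The fallback replaces the labile bromide by a bench-stable allyl donor and palladium umpolung. It sets out from 18. DIC esterification with 2-{[(methoxycarbonyl)oxy]methyl}prop-2-enoic acid gives the carbonate ester F1. RCM with the same ruthenium catalyst gives the isolable carbonate butenolide F2. Pd(PPh3)4 (cat.) and InI in THF at high dilution then ionise the activated primary allylic carbonate (much faster than the C3 acetate), transmetalate to the allylindium and add it to the enal through a closed transition state. This comes back to the route at 22.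

Step 13 (Mitsunobu at a hindered allylic carbinol; elimination or SN2′ may compete). The fallback avoids the inversion by setting 8β-OH directly through an open transition state. It sets out from 18. Esterification with 2-[(tributylstannyl)methyl]prop-2-enoic acid gives the stannyl acrylate F3, and RCM gives the stannylmethyl butenolide F4. BF3·OEt2 in CH2Cl2 at −78 °C and high dilution then promotes allylstannane addition to the enal through an antiperiplanar open transition state (syn-selective, again anti to the C6 substituent), giving the 8β-alcohol F5. Acylation with angelic acid through its 2,4,6-trichlorobenzoyl mixed anhydride (retention) comes back to the route at 24.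

Step 7 (reagent control at C3 with an α-branched Z-enal; chloroborane against the acetal). The fallback is a catalytic Lewis-base-activated Mukaiyama aldol. It sets out from 4. TMSOTf and Et3N give the silyl enol ether F6. SiCl4 with a chiral bisphosphoramide catalyst adds F6 to 12 at −78 °C (conjugated aldehydes are the best acceptors for this system), and aqueous work-up comes back to the route at 14.

**Further compounds**
F1 | step 12 | (2E,4S,6S,7Z,9S,10E)-6-(acetyloxy)-4-[(tert-butyldimethylsilyl)oxy]-7-{[(tert-butyldiphenylsilyl)oxy]methyl}-3-methyl-1-oxododeca-2,7,10-trien-9-yl 2-{[(methoxycarbonyl)oxy]methyl}prop-2-enoate | C/C=C/[C@H](OC(=O)C(=C)COC(=O)OC)/C=C(/CO[Si](c1ccccc1)(c1ccccc1)C(C)(C)C)[C@@H](OC(C)=O)C[C@H](O[Si](C)(C)C(C)(C)C)/C(C)=C/C=O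
F2 | step 12 | (2E,4S,6S,7Z)-4-[(tert-butyldimethylsilyl)oxy]-7-{[(tert-butyldiphenylsilyl)oxy]methyl}-8-[(2R)-4-{[(methoxycarbonyl)oxy]methyl}-5-oxo-2,5-dihydrofuran-2-yl]-3-methyl-1-oxoocta-2,7-dien-6-yl acetate | O=C1O[C@@H](C=C1COC(=O)OC)/C=C(/CO[Si](c2ccccc2)(c2ccccc2)C(C)(C)C)[C@@H](OC(C)=O)C[C@H](O[Si](C)(C)C(C)(C)C)/C(C)=C/C=O
F3 | step 13 | (2E,4S,6S,7Z,9S,10E)-6-(acetyloxy)-4-[(tert-butyldimethylsilyl)oxy]-7-{[(tert-butyldiphenylsilyl)oxy]methyl}-3-methyl-1-oxododeca-2,7,10-trien-9-yl 2-[(tributylstannyl)methyl]prop-2-enoate | C/C=C/[C@H](OC(=O)C(=C)C[Sn](CCCC)(CCCC)CCCC)/C=C(/CO[Si](c1ccccc1)(c1ccccc1)C(C)(C)C)[C@@H](OC(C)=O)C[C@H](O[Si](C)(C)C(C)(C)C)/C(C)=C/C=O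
F4 | step 13 | (2E,4S,6S,7Z)-4-[(tert-butyldimethylsilyl)oxy]-7-{[(tert-butyldiphenylsilyl)oxy]methyl}-3-methyl-1-oxo-8-{(2R)-5-oxo-4-[(tributylstannyl)methyl]-2,5-dihydrofuran-2-yl}octa-2,7-dien-6-yl acetate | O=C1O[C@@H](C=C1C[Sn](CCCC)(CCCC)CCCC)/C=C(/CO[Si](c2ccccc2)(c2ccccc2)C(C)(C)C)[C@@H](OC(C)=O)C[C@H](O[Si](C)(C)C(C)(C)C)/C(C)=C/C=O
F5 | step 13 | (1S,3S,4Z,6R,7R,8R,9E)-3-acetoxy-1-[(tert-butyldimethylsilyl)oxy]-15-[(tert-butyldiphenylsilyl)oxy]-8-hydroxygermacra-4,9,11(13)-trien-12,6-olide | C=C1C(=O)O[C@@H]2/C=C(/CO[Si](c3ccccc3)(c3ccccc3)C(C)(C)C)[C@@H](OC(C)=O)C[C@H](O[Si](C)(C)C(C)(C)C)/C(C)=C/[C@@H](O)[C@@H]12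
F6 | step 7 | (3E)-5,5-dimethoxy-3-methyl-2-[(trimethylsilyl)oxy]penta-1,3-diene | C=C(O[Si](C)(C)C)/C(C)=C/C(OC)OC
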